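In ring A (C6–C11) of the spiro[5.5]undecane, C9 (CHBr) and C7 (CMe–OH) sit 1,3 to each other across C8, the spacing produced when an aldehyde carbon adds to the CH2 terminus of an isopropenyl group. The route therefore rests on the C8–C9 disconnection: one catalytic asymmetric carbonyl–ene cyclisation forges that bond, closes ring A, sets the C9 carbinol as the first stereocentre and leaves a C7 methylidene for later hydration. Its substrate is an achiral aldehyde, OHC–CH2–CMe2– attached to the quaternary ring carbon of a cyclohexanone ethylene ketal that also carries the isopropenyl group; ring B stays a symmetric ketal, and C7 and spiro C6 are relayed from C9 afterwards.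

Key step: step 7

Numbering in names: spiro[5.5]undecane, C1–C5 = ring B, C6 = spiro carbon, C7–C11 = ring A (C7 Me/OH, C9 Br, C11 gem-dimethyl).
Assumption: the antipode of the chromium catalyst that gives the (9S)-alcohol is identified in a pilot run (MTPA esters); both antipodes derive from commercial cis-1-amino-2-indanol.
Remark: from step 10 onwards no step generates the C7 alkoxide, because with the equatorial C9 bromide it is aligned for Grob fragmentation.

Step 1
Reactants: 1 1,4-dioxaspiro[4.5]decane-8-carboxylic acid; 2 3-methylbut-2-en-1-ol (prenol)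
Product: 3 3-methylbut-2-en-1-yl 1,4-dioxaspiro[4.5]decane-8-carboxylate
Conditions: DCC, DMAP (cat.), CH2Cl2, 0 °C → rt
Reagents that add atoms: none
Why: Steglich esterification joins an unhindered acid and a primary allylic alcohol under neutral conditions that leave the ketal and the trisubstituted alkene untouched.

Step 2
Reactants: 3 3-methylbut-2-en-1-yl 1,4-dioxaspiro[4.5]decane-8-carboxylate
Product: 6 8-(2-methylbut-3-en-2-yl)-1,4-dioxaspiro[4.5]decane-8-carboxylic acid, via silyl ketene acetal 4 (not isolated), via trimethylsilyl ester 5 (not isolated)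
Conditions: LDA, THF, −78 °C; TMSCl, −78 °C → rt, then 65 °C; then H2O (pH 4 buffer)
Reagents that add atoms: none
Why: Ireland–Claisen rearrangement, in which the tetrasubstituted silyl ketene acetal undergoes a chair-like [3,3] shift that bonds the ring carbon to the dimethyl-substituted allyl terminus and so creates both contiguous quaternary carbons (no stereocentre arises because ring B is symmetric).

Step 3
Reactants: 6 8-(2-methylbut-3-en-2-yl)-1,4-dioxaspiro[4.5]decane-8-carboxylic acid
Product: 9 1-[8-(2-methylbut-3-en-2-yl)-1,4-dioxaspiro[4.5]decan-8-yl]ethan-1-one, via lithium carboxylate 7 (not isolated), via dilithium gem-diolate 8 (not isolated)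
Conditions: MeLi (3 equiv), Et2O, 0 °C → rt; inverse quench into ice-water
Reagents that add atoms: methyllithium, [Li]C
Why: Addition of methyllithium to a lithium carboxylate (acid-to-methyl-ketone synthesis) stops at the stable gem-diolate, which releases the ketone only on quench, and the congested environment suppresses a second addition.

Step 4
Reactants: 9 1-[8-(2-methylbut-3-en-2-yl)-1,4-dioxaspiro[4.5]decan-8-yl]ethan-1-one
Product: 10 8-(2-methylbut-3-en-2-yl)-8-(prop-1-en-2-yl)-1,4-dioxaspiro[4.5]decane
Conditions: Ph3PCH3Br, KOtBu, toluene, rt → 90 °C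
Reagents that add atoms: methyltriphenylphosphonium bromide, C[P+](c1ccccc1)(c1ccccc1)c1ccccc1.[Br-]
Why: Wittig methylenation with the small methylide at elevated temperature is the standard olefination of hindered methyl ketones and tolerates the ketal and the vinyl group.

Step 5
Reactants: 10 8-(2-methylbut-3-en-2-yl)-8-(prop-1-en-2-yl)-1,4-dioxaspiro[4.5]decane
Product: 12 3-methyl-3-[8-(prop-1-en-2-yl)-1,4-dioxaspiro[4.5]decan-8-yl]butan-1-ol, via alkyl(disiamyl)borane 11 (not isolated)
Conditions: Sia2BH (from BH3·THF and 2-methylbut-2-ene), THF, 0 °C; then NaOH, H2O2, 0 °C → rt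
Reagents that add atoms: hydrogen peroxide, OO
Why: Anti-Markovnikov hydroboration–oxidation with a bulky dialkylborane, whose rate drops steeply from monosubstituted to 1,1-disubstituted alkenes, should take the vinyl group and spare the far more congested isopropenyl group.

Step 6
Reactants: 12 3-methyl-3-[8-(prop-1-en-2-yl)-1,4-dioxaspiro[4.5]decan-8-yl]butan-1-ol
Product: 13 3-methyl-3-[8-(prop-1-en-2-yl)-1,4-dioxaspiro[4.5]decan-8-yl]butanal
Conditions: Dess–Martin periodinane, pyridine, CH2Cl2, 0 °C → rt
Reagents that add atoms: none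
Why: Buffered Dess–Martin oxidation takes the primary alcohol to the aldehyde without acid, so neither the ketal nor a premature racemic ene closure is put at risk.

Step 7
Reactants: 13 3-methyl-3-[8-(prop-1-en-2-yl)-1,4-dioxaspiro[4.5]decan-8-yl]butanal
Product: 14 (9S)-3,3-(ethylenedioxy)-11,11-dimethyl-7-methylidenespiro[5.5]undecan-9-ol
Conditions: Cr(III)Cl complex of the tridentate Schiff base from cis-1-amino-2-indanol and 3-(1-adamantyl)-2-hydroxy-5-methylbenzaldehyde (5–10 mol%, antipode giving 9S), 4 Å MS, toluene, rt
Reagents that add atoms: none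
Why: The chromium(III) Lewis acid binds the aldehyde oxygen, the terminal CH2 of the isopropenyl group attacks the carbonyl carbon and a hydrogen of the isopropenyl methyl passes to oxygen in a concerted, asynchronous six-centre process (type II carbonyl–ene); the closest known reaction type is the catalytic asymmetric cyclisation of 5-methylhex-5-enals to 3-methylenecyclohexanols. Ring A closes as a six-membered carbocycle through a chair-like transition state, exo with respect to the C=O (6-exo-trig) and with both alkene carbons inside the new ring (6-(2,4) mode). C9 is the only stereocentre formed, and because the substrate is achiral with a symmetric ring B its configuration is decided solely by which aldehyde enantioface the chiral ligand shell leaves open. The step needs ene rather than cationic Prins behaviour and one alkene regioisomer: the only allylic hydrogens are those of the methyl group, the other allylic position being the quaternary ring carbon, so only the exocyclic 7-methylidene product can arise, and the mild catalyst with molecular sieves should leave the dioxolane intact. The two contiguous quaternary carbons of the tether bias the chain towards the folded conformer and so favour cyclisation over intermolecular reaction.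

Step 8
Reactants: 14 (9S)-3,3-(ethylenedioxy)-11,11-dimethyl-7-methylidenespiro[5.5]undecan-9-ol
Product: 15 (7S,9S)-3,3-(ethylenedioxy)-11,11-dimethylspiro[5.5]undecan-9-ol 7-spiro-oxirane (7,7-epoxymethano; epoxide O cis to the 9-OH)
Conditions: VO(acac)2 (cat.), t-BuOOH, CH2Cl2, 0 °C → rt
Reagents that add atoms: tert-butyl hydroperoxide, CC(C)(C)OO
Why: Vanadium-catalysed hydroxyl-directed epoxidation of the homoallylic alcohol, in which the alkoxide-bound peroxovanadium species (chair with axial C9–O) delivers oxygen to the methylidene face cis to the C9 oxygen and so sets C7.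

Step 9
Reactants: 15 (7S,9S)-3,3-(ethylenedioxy)-11,11-dimethylspiro[5.5]undecan-9-ol 7-spiro-oxirane
Product: 16 (7S,9S)-3,3-(ethylenedioxy)-7,11,11-trimethylspiro[5.5]undecane-7,9-diol (cis-1,3-diol)
Conditions: LiEt3BH, THF, 0 °C → rt; then H2O
Reagents that add atoms: none
Why: Hydride opening of the 2,2-disubstituted oxirane by SN2 attack at its unsubstituted CH2 terminus turns that carbon into the C7 methyl group and leaves the C7–O bond, hence the cis-diol configuration, untouched.

Step 10
Reactants: 16 (7S,9S)-3,3-(ethylenedioxy)-7,11,11-trimethylspiro[5.5]undecane-7,9-diol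
Product: 17 (7S,9R)-9-bromo-3,3-(ethylenedioxy)-7,11,11-trimethylspiro[5.5]undecan-7-ol (Br trans to OH)
Conditions: PPh3, CBr4, CH2Cl2, 0 °C → rt
Reagents that add atoms: carbon tetrabromide, BrC(Br)(Br)Br
Why: Appel bromination, in which only the secondary C9 alkoxyphosphonium can be displaced by bromide (SN2, inversion, axial leaving group and equatorial entry), while the tertiary alcohol is too hindered to react and, being cis, cannot close an oxetane.

Step 11
Reactants: 17 (7S,9R)-9-bromo-3,3-(ethylenedioxy)-7,11,11-trimethylspiro[5.5]undecan-7-ol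
Product: 18 (7S,9R)-9-bromo-7-hydroxy-7,11,11-trimethylspiro[5.5]undecan-3-one
Conditions: 1 M aq. HCl, THF, rt
Reagents that add atoms: water, O
Why: Acid-catalysed ketal hydrolysis under dilute aqueous conditions is mild enough not to dehydrate the tertiary alcohol or solvolyse the secondary bromide.

Step 12
Reactants: 18 (7S,9R)-9-bromo-7-hydroxy-7,11,11-trimethylspiro[5.5]undecan-3-one
Product: 19 (7S,9R)-9-bromo-7-hydroxy-7,11,11-trimethylspiro[5.5]undeca-1,4-dien-3-one
Conditions: IBX (3 equiv), DMSO, 75–80 °C
Reagents that add atoms: none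
Why: IBX α,β-dehydrogenation of the ketone, run twice in one flask, gives the cross-conjugated dienone (quaternary C6 blocks aromatisation) under non-basic conditions that keep the γ-bromo alcohol intact.

Step 13
Reactants: 19 (7S,9R)-9-bromo-7-hydroxy-7,11,11-trimethylspiro[5.5]undeca-1,4-dien-3-one
Product: 20 (6S,7S,9R)-9-bromo-7-hydroxy-7,11,11-trimethylspiro[5.5]undec-1-en-3-one
Conditions: [Ir(cod)(PCy3)(py)]PF6 (5 mol%), H2 (1 atm), CH2Cl2, 0 °C, stopped after 1 equiv H2
Reagents that add atoms: none
Why: Hydroxyl-directed homogeneous hydrogenation, in which the axial tertiary C7–OH binds iridium and is gauche only to C5, so hydrogen is delivered to the C4=C5 arm cis to the hydroxyl while the anti C1=C2 arm stays out of reach, which fixes spiro C6 as S.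

Step 14
Reactants: 20 (6S,7S,9R)-9-bromo-7-hydroxy-7,11,11-trimethylspiro[5.5]undec-1-en-3-one
Product: 21 (6S,7S,9R)-9-bromo-3-[(E)-bromomethylidene]-7,11,11-trimethylspiro[5.5]undec-1-en-7-ol
Conditions: Ph3PCH2Br·Br (slight excess over base), NaHMDS, THF, −78 → 0 °C
Reagents that add atoms: (bromomethyl)triphenylphosphonium bromide, BrC[P+](c1ccccc1)(c1ccccc1)c1ccccc1.[Br-]
Why: Wittig bromomethylenation of the enone carbonyl gives the 1-bromodiene directly, the ylide being too weak a base to deprotonate the tertiary alcohol when no free amide remains, and the E isomer (Br cis to C4H2) is to be separated chromatographically from any Z isomer.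

Compound list
1 | 1,4-dioxaspiro[4.5]decane-8-carboxylic acid | OC(=O)C1CCC2(CC1)OCCO2 | starting material
2 | 3-methylbut-2-en-1-ol (prenol) | CC(C)=CCO | starting material
3 | 3-methylbut-2-en-1-yl 1,4-dioxaspiro[4.5]decane-8-carboxylate | CC(C)=CCOC(=O)C1CCC2(CC1)OCCO2 | intermediate
4 | silyl ketene acetal: trimethyl{[(3-methylbut-2-en-1-yl)oxy](1,4-dioxaspiro[4.5]decan-8-ylidene)methoxy}silane | CC(C)=CCOC(O[Si](C)(C)C)=C1CCC2(CC1)OCCO2 | intermediate
5 | trimethylsilyl ester: trimethylsilyl 8-(2-methylbut-3-en-2-yl)-1,4-dioxaspiro[4.5]decane-8-carboxylate | C=CC(C)(C)C1(C(=O)O[Si](C)(C)C)CCC2(CC1)OCCO2 | intermediate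
6 | 8-(2-methylbut-3-en-2-yl)-1,4-dioxaspiro[4.5]decane-8-carboxylic acid | C=CC(C)(C)C1(C(=O)O)CCC2(CC1)OCCO2 | intermediate
7 | lithium carboxylate: lithium 8-(2-methylbut-3-en-2-yl)-1,4-dioxaspiro[4.5]decane-8-carboxylate | [Li+].[O-]C(=O)C1(C(C)(C)C=C)CCC2(CC1)OCCO2 | intermediate
8 | dilithium gem-diolate: dilithium 1-[8-(2-methylbut-3-en-2-yl)-1,4-dioxaspiro[4.5]decan-8-yl]ethane-1,1-diolate | [Li+].[Li+].CC([O-])([O-])C1(C(C)(C)C=C)CCC2(CC1)OCCO2 | intermediate
9 | 1-[8-(2-methylbut-3-en-2-yl)-1,4-dioxaspiro[4.5]decan-8-yl]ethan-1-one | CC(=O)C1(C(C)(C)C=C)CCC2(CC1)OCCO2 | intermediate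
10 | 8-(2-methylbut-3-en-2-yl)-8-(prop-1-en-2-yl)-1,4-dioxaspiro[4.5]decane | C=CC(C)(C)C1(C(C)=C)CCC2(CC1)OCCO2 | intermediate
11 | alkyl(disiamyl)borane: bis(3-methylbutan-2-yl){3-methyl-3-[8-(prop-1-en-2-yl)-1,4-dioxaspiro[4.5]decan-8-yl]butyl}borane | CC(C)C(C)B(CCC(C)(C)C1(C(C)=C)CCC2(CC1)OCCO2)C(C)C(C)C | intermediate
12 | 3-methyl-3-[8-(prop-1-en-2-yl)-1,4-dioxaspiro[4.5]decan-8-yl]butan-1-ol | OCCC(C)(C)C1(C(C)=C)CCC2(CC1)OCCO2 | intermediate
13 | 3-methyl-3-[8-(prop-1-en-2-yl)-1,4-dioxaspiro[4.5]decan-8-yl]butanal | O=CCC(C)(C)C1(C(C)=C)CCC2(OCCO2)CC1 | intermediate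
14 | (9S)-3,3-(ethylenedioxy)-11,11-dimethyl-7-methylidenespiro[5.5]undecan-9-ol | CC1(C)C[C@H](O)CC(=C)C12CCC3(OCCO3)CC2 | intermediate
15 | (7S,9S)-3,3-(ethylenedioxy)-11,11-dimethylspiro[5.5]undecan-9-ol 7-spiro-oxirane (epoxide O cis to 9-OH) | CC1(C)C[C@H](O)C[C@@]4(CO4)C12CCC3(OCCO3)CC2 | intermediate
16 | (7S,9S)-3,3-(ethylenedioxy)-7,11,11-trimethylspiro[5.5]undecane-7,9-diol | CC1(C)C[C@H](O)C[C@](C)(O)C12CCC3(OCCO3)CC2 | intermediate
17 | (7S,9R)-9-bromo-3,3-(ethylenedioxy)-7,11,11-trimethylspiro[5.5]undecan-7-ol | CC1(C)C[C@@H](Br)C[C@](C)(O)C12CCC3(OCCO3)CC2 | intermediate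
18 | (7S,9R)-9-bromo-7-hydroxy-7,11,11-trimethylspiro[5.5]undecan-3-one | CC1(C)C[C@@H](Br)C[C@](C)(O)C12CCC(=O)CC2 | intermediate
19 | (7S,9R)-9-bromo-7-hydroxy-7,11,11-trimethylspiro[5.5]undeca-1,4-dien-3-one | CC1(C)C[C@@H](Br)C[C@](C)(O)C12C=CC(=O)C=C2 | intermediate
20 | (6S,7S,9R)-9-bromo-7-hydroxy-7,11,11-trimethylspiro[5.5]undec-1-en-3-one | CC1(C)C[C@@H](Br)C[C@](C)(O)[C@@]12C=CC(=O)CC2 | intermediate
21 | (6S,7S,9R)-9-bromo-3-[(E)-bromomethylidene]-7,11,11-trimethylspiro[5.5]undec-1-en-7-ol | CC1(C)C[C@@H](Br)C[C@](C)(O)[C@@]12C=C/C(=C/Br)CC2 | target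

Total step count: 14. Longest linear sequence: 14 steps (fully linear from 1).

Steps most likely to fail

Step 7. The catalyst may discriminate the aldehyde enantiofaces poorly on this neopentyl-type substrate, or turn over slowly at the doubly quaternary tether. The fallback sets out from 13 and comes back at 14. Ring A is closed without asymmetric induction by a dimethylaluminium chloride-promoted type II carbonyl–ene reaction (Me2AlCl, CH2Cl2, −78 °C), which should give racemic 3,3-(ethylenedioxy)-11,11-dimethyl-7-methylidenespiro[5.5]undecan-9-ol F1. Classical resolution follows: esterification with (S)-O-methylmandelic acid (DCC, DMAP, CH2Cl2) should give (9S)-3,3-(ethylenedioxy)-11,11-dimethyl-7-methylidenespiro[5.5]undecan-9-yl (2S)-2-methoxy-2-phenylacetate F2 and its (9R)-configured diastereomeric ester F3. These are separated by chromatography, and saponification of F2 (LiOH, THF/H2O) returns 14.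

Step 13. Hydroxyl direction may not differentiate the two enone arms sufficiently, or hydrogenation may run on to the saturated ketone. The fallback sets out from 18 and comes back at 20, bypassing the dienone. Ketone 18 is dehydrogenated once (IBX, 1.2 equiv, DMSO, 65 °C) without stereocontrol, giving 20 together with its C6 epimer, (6R,7S,9R)-9-bromo-7-hydroxy-7,11,11-trimethylspiro[5.5]undec-1-en-3-one F4. The two are separated by chromatography, and F4 is hydrogenated back to 18 (H2, (Ph3P)3RhCl, benzene) and recycled, so material converges on 20.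

Step 14. Oxaphosphetane formation may show little or the wrong E/Z preference, because the two flanks of the carbonyl (vinylic CH and CH2) differ little in size. The fallback sets out from 20 and comes back at 21, correcting geometry after olefination instead of during it. The Z isomer, (6S,7S,9R)-9-bromo-3-[(Z)-bromomethylidene]-7,11,11-trimethylspiro[5.5]undec-1-en-7-ol F5, is separated on AgNO3-impregnated silica. It is then subjected to triplet-sensitised E/Z photoisomerisation of the bromodiene (thioxanthone, 405 nm, MeCN) and the resulting mixture is separated again; repeated cycles funnel F5 into 21.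

Further compounds
F1 | step 7 | racemic 3,3-(ethylenedioxy)-11,11-dimethyl-7-methylidenespiro[5.5]undecan-9-ol | CC1(C)CC(O)CC(=C)C12CCC3(OCCO3)CC2
F2 | step 7 | (9S)-3,3-(ethylenedioxy)-11,11-dimethyl-7-methylidenespiro[5.5]undecan-9-yl (2S)-2-methoxy-2-phenylacetate | CC1(C)C[C@H](OC(=O)[C@@H](OC)c5ccccc5)CC(=C)C12CCC3(OCCO3)CC2
F3 | step 7 | (9R)-3,3-(ethylenedioxy)-11,11-dimethyl-7-methylidenespiro[5.5]undecan-9-yl (2S)-2-methoxy-2-phenylacetate | CC1(C)C[C@@H](OC(=O)[C@@H](OC)c5ccccc5)CC(=C)C12CCC3(OCCO3)CC2
F4 | step 13 | (6R,7S,9R)-9-bromo-7-hydroxy-7,11,11-trimethylspiro[5.5]undec-1-en-3-one | CC1(C)C[C@@H](Br)C[C@](C)(O)[C@]12C=CC(=O)CC2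
F5 | step 14 | (6S,7S,9R)-9-bromo-3-[(Z)-bromomethylidene]-7,11,11-trimethylspiro[5.5]undec-1-en-7-ol | CC1(C)C[C@@H](Br)C[C@](C)(O)[C@@]12C=C/C(=C\Br)CC2
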